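**Remark:** the SMILES is read as the (2S)-flavanone with an (E)-geranyl group at C6. Flavanone locants (O1, C2, C3, C4, C4a, C5 to C8, C8a) are used for these atoms throughout, also in open-chain precursors.

## Retrosynthetic overview

1. The target comes from the bis-MOM flavanone 14 by MOM removal and methylation of the non-chelated 7-OH; ring C is the only ring that has to be made.
2. Ring C is built in one flask from chloroarene 5 and the (S)-hydroxy Weinreb amide 8: first C4–C4a (aryllithium acylation, held as the tetrahedral lithium hemiaminal), then ring closure through O1–C8a by addition of the C2 alkoxide to the aryne C8a≡C8.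
3. Enabling feature: on ring A, C8a lies between C4a (which carries the C4 chain) and C8–H, and C8–H is flanked by the C7 oxygen. Chlorine at C8a plus the acidic H-8 is therefore a latent aryne next to the tether. The tether O1–C2–C3–C4–C4a reaches only C8a (six-membered ring C), the C7 oxygen polarises the aryne the same way, and the carbanion lands on C8, where the target has H.
4. Ring A comes from 5-chlororesorcinol: with MOM ethers on both oxygens and geranyl between them the arene is symmetric, so its two ring CH positions are equivalent. C2 is set by Noyori hydrogenation of a commercial β-keto ester.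
5. Ring order: rings A and B are bought, ring C is formed in step 5, then deprotection and 7-O-methylation.

Key step: step 5

## Route

Step 1
Reactants: 1 5-chlorobenzene-1,3-diol (5-chlororesorcinol)
Product: 2 5-chloro-1,3-bis(methoxymethoxy)benzene
Conditions: MOMCl, i-Pr2NEt, CH2Cl2, 0 °C → rt
Reagents that add atoms: chloromethyl methyl ether (MOMCl), COCCl
Why: Base-mediated O-alkylation of both phenols (Williamson-type etherification) installs the two MOM ethers that later direct both ring metalations and come off under mild acid.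

Step 2
Reactants: 2 5-chloro-1,3-bis(methoxymethoxy)benzene; 3 geranyl bromide [(2E)-1-bromo-3,7-dimethylocta-2,6-diene]
Product: 5 5-chloro-2-[(2E)-3,7-dimethylocta-2,6-dien-1-yl]-1,3-bis(methoxymethoxy)benzene, via aryllithium 4 (not isolated)
Conditions: n-BuLi, THF, −40 °C; CuBr·SMe2 (10 mol %), 3, −78 °C → rt
Reagents that add atoms: none
Why: Directed ortho-metalation should occur at the C–H flanked by the two chelating MOM ethers, and copper-catalysed SN2 allylation of the aryllithium by the primary allylic bromide keeps the E alkene.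

Step 3
Reactants: 6 ethyl 3-(3,4-dimethoxyphenyl)-3-oxopropanoate
Product: 7 ethyl (3S)-3-(3,4-dimethoxyphenyl)-3-hydroxypropanoate
Conditions: RuCl2[(R)-BINAP] (0.5 mol %), H2 (50 atm), EtOH, 80 °C
Reagents that add atoms: none
Why: Noyori asymmetric hydrogenation of a β-keto ester, in which the ester-chelated ketone is reduced on one face by the Ru–BINAP hydride; (R)-BINAP is the antipode expected to give the (S)-carbinol that becomes C2.

Step 4
Reactants: 7 ethyl (3S)-3-(3,4-dimethoxyphenyl)-3-hydroxypropanoate
Product: 8 (3S)-3-(3,4-dimethoxyphenyl)-3-hydroxy-N-methoxy-N-methylpropanamide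
Conditions: MeNH(OMe)·HCl, i-PrMgCl, THF, −20 → 0 °C; aq NH4Cl
Reagents that add atoms: N,O-dimethylhydroxylamine hydrochloride, CNOC.Cl
Why: Weinreb amide formation by aminolysis of the ester with the chloromagnesium amide made in the flask, the hydroxyl riding along as its magnesium alkoxide so that the C2 centre is untouched.

Step 5
Reactants: 5 5-chloro-2-[(2E)-3,7-dimethylocta-2,6-dien-1-yl]-1,3-bis(methoxymethoxy)benzene; 8 (3S)-3-(3,4-dimethoxyphenyl)-3-hydroxy-N-methoxy-N-methylpropanamide
Product: 14 (2S)-2-(3,4-dimethoxyphenyl)-6-[(2E)-3,7-dimethylocta-2,6-dien-1-yl]-5,7-bis(methoxymethoxy)-2,3-dihydro-4H-chromen-4-one, via aryllithium 9 (not isolated), via lithium alkoxide 10 (not isolated), via tetrahedral adduct 11 (not isolated), via aryne 12 (not isolated), via cyclised aryllithium 13 (not isolated)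
Conditions: 5, n-BuLi, THF, −78 °C; 8 + lithium 2,2,6,6-tetramethylpiperidide (LiTMP, 1.0 equiv), THF, −78 °C, added to 9, −78 → −60 °C; LiTMP (1.5 equiv), −78 → −20 °C; inverse quench into aq NH4Cl, 0 °C
Reagents that add atoms: none
Why: Proposed new method: aryllithium 9 adds to the Weinreb amide of alkoxide 10 to give the chelated dilithium hemiaminal 11, which is not a ketone and so cannot undergo retro-aldol, enolisation or dehydration; LiTMP then removes the only remaining ring proton H-8 (flanked by Cl at C8a and the C7 MOM ether), LiCl is lost, and aryne 12 (C8a≡C8) is captured at C8a by the tethered C2 lithium alkoxide, closing ring C through the O1–C8a bond to give aryllithium 13, which the quench converts into H-8 and the C4 ketone. The closest known reaction types are the base-induced aryne cyclisation of haloarenes carrying a tethered alkoxide (benzyne route to chromans) and the acylation of ortho-metalated arenes by Weinreb amides; the new element is their union in one flask with the tetrahedral intermediate serving as tether and carbonyl mask. Ring C closes in a formal 6-exo-dig mode, by addition across the in-plane π bond of the aryne, driven by release of aryne strain. No stereocentre is created: C2 comes unchanged from 8 because neither its C–O nor its C–H bond is touched, and the transient C4 hemiaminal centre is erased on work-up. Regioselectivity is needed at three points and is secured by the substrate: both ring CH of 5 are equivalent by symmetry, only H-8 is left for the second metalation so only the C8a≡C8 aryne can form, and the tether can reach only C8a while the C7 oxygen polarises the aryne in the same sense. Chemoselectivity against intermolecular capture of the aryne rests on the intramolecular six-membered closure and on the hindered, weakly nucleophilic amide base.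

Step 6
Reactants: 14 (2S)-2-(3,4-dimethoxyphenyl)-6-[(2E)-3,7-dimethylocta-2,6-dien-1-yl]-5,7-bis(methoxymethoxy)-2,3-dihydro-4H-chromen-4-one
Product: 15 (2S)-2-(3,4-dimethoxyphenyl)-6-[(2E)-3,7-dimethylocta-2,6-dien-1-yl]-5,7-dihydroxy-2,3-dihydro-4H-chromen-4-one
Conditions: 2 M aq HCl, MeOH, 40 °C
Reagents that add atoms: none
Why: Acid-catalysed acetal solvolysis (MOM cleavage) frees both phenols, and the mild acid and low temperature are chosen to leave the geranyl alkenes and the benzylic C2–O1 ether intact.

Step 7
Reactants: 15 (2S)-2-(3,4-dimethoxyphenyl)-6-[(2E)-3,7-dimethylocta-2,6-dien-1-yl]-5,7-dihydroxy-2,3-dihydro-4H-chromen-4-one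
Product: 16 (2S)-2-(3,4-dimethoxyphenyl)-6-[(2E)-3,7-dimethylocta-2,6-dien-1-yl]-5-hydroxy-7-methoxy-2,3-dihydro-4H-chromen-4-one (CNP0310479.1)
Conditions: MeOH (1.2 equiv), PPh3, DIAD, THF, 0 °C → rt
Reagents that add atoms: methanol, CO
Why: Mitsunobu alkylation should methylate only the acidic, non-chelated 7-OH because the 5-OH is locked in a hydrogen bond to the C4 carbonyl, and the neutral conditions avoid the base-induced ring opening that would erode C2.

## Compound list

1 | 5-chlorobenzene-1,3-diol (5-chlororesorcinol) | Oc1cc(Cl)cc(O)c1 | starting material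
2 | 5-chloro-1,3-bis(methoxymethoxy)benzene | COCOc1cc(Cl)cc(OCOC)c1 | intermediate
3 | geranyl bromide, (2E)-1-bromo-3,7-dimethylocta-2,6-diene | BrC/C=C(\C)CCC=C(C)C | starting material
4 | [4-chloro-2,6-bis(methoxymethoxy)phenyl]lithium | [Li]c1c(OCOC)cc(Cl)cc1OCOC | intermediate (not isolated)
5 | 5-chloro-2-[(2E)-3,7-dimethylocta-2,6-dien-1-yl]-1,3-bis(methoxymethoxy)benzene | COCOc1cc(Cl)cc(OCOC)c1C/C=C(\C)CCC=C(C)C | intermediate
6 | ethyl 3-(3,4-dimethoxyphenyl)-3-oxopropanoate | CCOC(=O)CC(=O)c1ccc(OC)c(OC)c1 | starting material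
7 | ethyl (3S)-3-(3,4-dimethoxyphenyl)-3-hydroxypropanoate | COc1ccc([C@@H](O)CC(=O)OCC)cc1OC | intermediate
8 | (3S)-3-(3,4-dimethoxyphenyl)-3-hydroxy-N-methoxy-N-methylpropanamide | COc1ccc([C@@H](O)CC(=O)N(C)OC)cc1OC | intermediate
9 | {2-chloro-5-[(2E)-3,7-dimethylocta-2,6-dien-1-yl]-4,6-bis(methoxymethoxy)phenyl}lithium (lithium on the carbon between Cl and OMOM) | COCOc1cc(Cl)c([Li])c(OCOC)c1C/C=C(\C)CCC=C(C)C | intermediate (not isolated)
10 | lithium (1S)-1-(3,4-dimethoxyphenyl)-3-[methoxy(methyl)amino]-3-oxopropan-1-olate (lithium alkoxide of 8) | COc1ccc([C@@H](O[Li])CC(=O)N(C)OC)cc1OC | intermediate (not isolated)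
11 | dilithium (3S)-1-{2-chloro-5-[(2E)-3,7-dimethylocta-2,6-dien-1-yl]-4,6-bis(methoxymethoxy)phenyl}-3-(3,4-dimethoxyphenyl)-1-[methoxy(methyl)amino]propane-1,3-diolate (tetrahedral adduct, both C4 epimers) | COc1ccc([C@@H](O[Li])CC(O[Li])(N(C)OC)c2c(Cl)cc(OCOC)c(C/C=C(\C)CCC=C(C)C)c2OCOC)cc1OC | intermediate (not isolated)
12 | aryne formed from 11 by loss of H-8 and Cl (triple bond C8a≡C8, both alkoxides still lithiated) | COc1ccc([C@@H](O[Li])CC(O[Li])(N(C)OC)C2=C(OCOC)C(C/C=C(\C)CCC=C(C)C)=C(OCOC)C#C2)cc1OC | intermediate (not isolated)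
13 | (2S)-8-lithio-4-(lithiooxy)-4-[methoxy(methyl)amino]-2-(3,4-dimethoxyphenyl)-6-[(2E)-3,7-dimethylocta-2,6-dien-1-yl]-5,7-bis(methoxymethoxy)chromane (both C4 epimers) | COc1ccc([C@@H]2CC(O[Li])(N(C)OC)c3c(OCOC)c(C/C=C(\C)CCC=C(C)C)c(OCOC)c([Li])c3O2)cc1OC | intermediate (not isolated)
14 | (2S)-2-(3,4-dimethoxyphenyl)-6-[(2E)-3,7-dimethylocta-2,6-dien-1-yl]-5,7-bis(methoxymethoxy)-2,3-dihydro-4H-chromen-4-one | COc1ccc([C@@H]2CC(=O)c3c(OCOC)c(C/C=C(\C)CCC=C(C)C)c(OCOC)cc3O2)cc1OC | intermediate
15 | (2S)-2-(3,4-dimethoxyphenyl)-6-[(2E)-3,7-dimethylocta-2,6-dien-1-yl]-5,7-dihydroxy-2,3-dihydro-4H-chromen-4-one | COc1ccc([C@@H]2CC(=O)c3c(O)c(C/C=C(\C)CCC=C(C)C)c(O)cc3O2)cc1OC | intermediate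
16 | (2S)-2-(3,4-dimethoxyphenyl)-6-[(2E)-3,7-dimethylocta-2,6-dien-1-yl]-5-hydroxy-7-methoxy-2,3-dihydro-4H-chromen-4-one (CNP0310479.1) | COc1ccc([C@@H]2CC(=O)c3c(cc(OC)c(C/C=C(\C)CCC=C(C)C)c3O)O2)cc1OC | target

## Step count and risks

Total step count: 7. Longest linear sequence: 5 steps (1 → 2 → 5 → 14 → 15 → 16, or equally 6 → 7 → 8 → 14 → 15 → 16).

**Step 5 (Proposed new method).**
- What may go wrong: the hindered aryllithium 9 may add to the amide too slowly at −78 °C and lose LiCl before acylation. After the second metalation the aryne may be intercepted intermolecularly by amide base instead of by the tethered alkoxide. Prolonged exposure to LiTMP may metalate the benzylic C2–H and erode its configuration.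
- Fallback (known chemistry), setting out from 5 and 8 and returning at 14: 5 is lithiated as in step 5, the alkoxide of 8 is added at −78 °C and the mixture is quenched cold with aq NH4Cl. This stops the sequence at the open-chain aldol (3S)-1-{2-chloro-5-[(2E)-3,7-dimethylocta-2,6-dien-1-yl]-4,6-bis(methoxymethoxy)phenyl}-3-(3,4-dimethoxyphenyl)-3-hydroxypropan-1-one F1. NaBH4 in MeOH at 0 °C reduces the ketone to (3S)-1-{2-chloro-5-[(2E)-3,7-dimethylocta-2,6-dien-1-yl]-4,6-bis(methoxymethoxy)phenyl}-3-(3,4-dimethoxyphenyl)propane-1,3-diol F2 (both C1 epimers are usable), which removes the base-sensitive aldol. Palladium-catalysed intramolecular etherification (Pd(OAc)2, 2-(di-tert-butylphosphino)-1,1'-binaphthyl, Cs2CO3, toluene, 70 °C) then forms the same O1–C8a bond; only the C3 hydroxyl can reach the chlorinated carbon through a six-membered ring. This gives (2S)-2-(3,4-dimethoxyphenyl)-6-[(2E)-3,7-dimethylocta-2,6-dien-1-yl]-5,7-bis(methoxymethoxy)-3,4-dihydro-2H-chromen-4-ol F3. Dess–Martin periodinane in CH2Cl2 buffered with NaHCO3 restores the C4 ketone and delivers 14.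

**Step 6.**
- What may go wrong: acid-promoted addition of the freed C5 or C7 hydroxyl to the C2''=C3'' double bond of the geranyl chain (chroman formation), and acid-induced reversible opening of the C2–O1 bond with loss of configuration.
- Fallback, setting out from 14 and returning at 15: the MOM ethers are exchanged for silyl ethers under aprotic, buffered conditions (TMSOTf, 2,2'-bipyridyl, CH2Cl2, 0 °C), which should give (2S)-2-(3,4-dimethoxyphenyl)-6-[(2E)-3,7-dimethylocta-2,6-dien-1-yl]-5,7-bis(trimethylsilyloxy)-2,3-dihydro-4H-chromen-4-one F4. The aryl silyl ethers are then hydrolysed by water at rt to give 15 without exposure to Brønsted acid.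

**Step 2.**
- What may go wrong: attack of the aryl nucleophile at the tertiary terminus of the allyl system (SN2′) giving the linalyl isomer, and Wurtz-type consumption of the bromide.
- Fallback, setting out from 2 (with 3) and returning at 5: aryllithium 4 is generated as before and transmetalated with ZnCl2 to [4-chloro-2,6-bis(methoxymethoxy)phenyl]zinc chloride F5. F5 is coupled with 3 under Pd(PPh3)4 catalysis (THF, rt) in a Negishi-type allyl–aryl coupling, which should form the C–C bond at the primary allyl terminus with the E geometry retained, giving 5.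

Further compounds
F1 | step 5 | (3S)-1-{2-chloro-5-[(2E)-3,7-dimethylocta-2,6-dien-1-yl]-4,6-bis(methoxymethoxy)phenyl}-3-(3,4-dimethoxyphenyl)-3-hydroxypropan-1-one | COc1ccc([C@@H](O)CC(=O)c2c(Cl)cc(OCOC)c(C/C=C(\C)CCC=C(C)C)c2OCOC)cc1OC
F2 | step 5 | (3S)-1-{2-chloro-5-[(2E)-3,7-dimethylocta-2,6-dien-1-yl]-4,6-bis(methoxymethoxy)phenyl}-3-(3,4-dimethoxyphenyl)propane-1,3-diol (both C1 epimers) | COc1ccc([C@@H](O)CC(O)c2c(Cl)cc(OCOC)c(C/C=C(\C)CCC=C(C)C)c2OCOC)cc1OC
F3 | step 5 | (2S)-2-(3,4-dimethoxyphenyl)-6-[(2E)-3,7-dimethylocta-2,6-dien-1-yl]-5,7-bis(methoxymethoxy)-3,4-dihydro-2H-chromen-4-ol (both C4 epimers) | COc1ccc([C@@H]2CC(O)c3c(OCOC)c(C/C=C(\C)CCC=C(C)C)c(OCOC)cc3O2)cc1OC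
F4 | step 6 | (2S)-2-(3,4-dimethoxyphenyl)-6-[(2E)-3,7-dimethylocta-2,6-dien-1-yl]-5,7-bis(trimethylsilyloxy)-2,3-dihydro-4H-chromen-4-one | COc1ccc([C@@H]2CC(=O)c3c(O[Si](C)(C)C)c(C/C=C(\C)CCC=C(C)C)c(O[Si](C)(C)C)cc3O2)cc1OC
F5 | step 2 | [4-chloro-2,6-bis(methoxymethoxy)phenyl]zinc chloride | Cl[Zn]c1c(OCOC)cc(Cl)cc1OCOC
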